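**Plan**

1. The 2,2-dimethylpyran ring is cut at O1–C2 and C4–C4a, back to a free C8a phenol and 3-methylbut-2-enal.
2. Ring A (C4a, C5, C6, C7, C8, C8a) is a salicylate whose ester-bearing C6 lies between C5 (arylethyl) and C7 (hydroxyl). C7, C8, C8a, C4a and C5 carry the pattern of C2, C3, C4, C5 and C6 of a 3-prenyl-4-alkoxy-6-arylethyl-2-pyrone, so C6 is cut out at C5–C6 and C6–C7, the ring oxygen of that pyrone takes its place, and the carbon returns as an acetate unit.
3. The pyrone is cut at the C3–prenyl bond, at the CH2–CH2 bond of the side chain and at the O-allyl bond, back to 4-hydroxy-6-methylpyran-2-one.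
4. Forward: the pyrone ring is bought, ring A is made from it in step 6, and the pyran ring is closed last (step 8) after both allyl ethers have been removed together.
5. The target has no stereocentre and no stereogenic double bond, so no stereochemistry has to be set.

Key step: step 6

Remark: both phenol oxygens that must end up free are carried as allyl ethers, since an aryl silyl ether would be at risk from the methoxide of step 6. The prenyl group is introduced before any allyl ether exists, because zerovalent palladium would ionize such ethers.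

**Route**

Step 1
Reactants: 1 4-hydroxybenzyl alcohol; 2 allyl bromide
Product: 3 4-(allyloxy)benzyl alcohol
Conditions: K2CO3, acetone, reflux
Reagents that add atoms: none
Why: Williamson etherification, in which K2CO3 deprotonates only the phenol (far more acidic than the benzylic alcohol), so the phenoxide oxygen alone is allylated.

Step 2
Reactants: 3 4-(allyloxy)benzyl alcohol
Product: 4 4-(allyloxy)benzyl bromide
Conditions: PBr3 (0.4 equiv), Et2O, 0 °C; used without storage
Reagents that add atoms: phosphorus tribromide, BrP(Br)Br
Why: Bromination of a primary benzylic alcohol with PBr3 (SN2 displacement of the phosphite ester by bromide) is standard, and the allyl ether should tolerate the short, cold exposure.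

Step 3
Reactants: 5 4-hydroxy-6-methylpyran-2-one; 6 3-methylbut-2-enyl acetate
Product: 7 4-hydroxy-6-methyl-3-(3-methylbut-2-enyl)pyran-2-one
Conditions: Pd(PPh3)4 (5 mol %), DBU (1.1 equiv), toluene, 80 °C
Reagents that add atoms: none
Why: Tsuji–Trost allylation, in which zerovalent palladium ionizes the acetate to the 1,1-dimethyl-π-allyl complex and the soft pyrone enolate attacks its unsubstituted terminus through C3, the only nucleophilic carbon of a 4-hydroxy-2-pyrone, while any O-allyl ether formed first is re-ionized by the catalyst and drains to the C-prenyl product.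

Step 4
Reactants: 7 4-hydroxy-6-methyl-3-(3-methylbut-2-enyl)pyran-2-one; 4 4-(allyloxy)benzyl bromide
Product: 8 6-[2-(4-allyloxyphenyl)ethyl]-4-hydroxy-3-(3-methylbut-2-enyl)pyran-2-one
Conditions: LiN(iPr)2 (2.3 equiv), THF–DMPU, −78 °C; then 4, −78 to −20 °C; aq. HCl work-up
Reagents that add atoms: none
Why: Dianion alkylation of a 4-hydroxy-6-methyl-2-pyrone, in which the second deprotonation takes place at the vinylogous C6 methyl group and this carbanion, the more reactive end of the dianion, is benzylated by SN2 displacement, C3 being already substituted.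

Step 5
Reactants: 8 6-[2-(4-allyloxyphenyl)ethyl]-4-hydroxy-3-(3-methylbut-2-enyl)pyran-2-one; 9 allyl alcohol
Product: 10 4-allyloxy-6-[2-(4-allyloxyphenyl)ethyl]-3-(3-methylbut-2-enyl)pyran-2-one
Conditions: PPh3, diisopropyl azodicarboxylate, THF, 0 °C to rt
Reagents that add atoms: none
Why: Mitsunobu etherification of the acidic enolic 4-hydroxyl (a vinylogous carboxylic acid) with a primary alcohol should give the 4-alkoxy-2-pyrone, and the blocked C3 excludes C-allylation.

Step 6
Reactants: 10 4-allyloxy-6-[2-(4-allyloxyphenyl)ethyl]-3-(3-methylbut-2-enyl)pyran-2-one; 11 1-(tert-butyldimethylsilyloxy)-1-methoxyethene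
Product: 16 methyl 4-allyloxy-6-[2-(4-allyloxyphenyl)ethyl]-2-hydroxy-3-(3-methylbut-2-enyl)benzoate, via pyrylium triflate 12 (not isolated), via 2H-pyran adduct 13 (not isolated), via dienyl diester 14 (not isolated), via cyclohexadienone keto ester 15 (not isolated)
Conditions: CF3SO3CH3 (1.1 equiv), CH2Cl2, 0 °C to rt; then 11 (1.5 equiv), −78 to 0 °C; then NaOMe (3 equiv), MeOH–THF, 0 °C to rt; aq. HCl work-up
Reagents that add atoms: none
Why: Proposed new method: CF3SO3CH3 alkylates the lactone carbonyl oxygen of 10 (a vinylogous carbonate) to the 2,4-dialkoxypyrylium salt 12, the neutral ketene acetal 11 adds at C6 with transfer of its silyl group to triflate to give 2H-pyran 13, and 13 opens by retro-oxa-6π electrocyclization to dienyl diester 14, in which the former ring oxygen is an ester carbonyl held cis to the chain by the C2=C3 geometry inherited from the ring. NaOMe (which also converts the silyl triflate into the methyl silyl ether) deprotonates the doubly activated CH2CO2Me group, and the enolate closes ring A onto that ester in a 6-(enolexo)-exo-trig Dieckmann condensation, so that in chromene numbering C5–C6 comes from the addition and C6–C7 from the closure; the expelled methoxide carries the methyl group of CF3SO3CH3, and keto ester 15 enolizes to salicylate 16 with the old ring oxygen as its phenolic hydroxyl. The nearest established chemistry is the ring transformation of pyrylium salts into benzene derivatives by carbanions such as those of nitromethane or malonates, which add next to the ring oxygen, open the 2H-pyran and reclose by aldol condensation onto the ketone so formed; here the 2-methoxy group turns that carbonyl into an ester, so the closure is an acylation that keeps the oxygen on the ring. No stereocentre is formed, and a C4=C5 isomer of 14 with the acetate arm turned away should equilibrate through the reversible electrocyclization and through the delocalized enolate. The step needs attack at C6 and not at C2 or C4: C6 is the only electrophilic ring carbon that bears no oxygen donor and has no prenyl group next to it, the silyl ketene acetal is too weakly basic to deprotonate the side chain of the pyrylium ion, and adducts at the two alkoxy-bearing carbons are ketals that can re-ionize under the silyl triflate present, whereas only the C6 adduct is drawn off irreversibly to the arene.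

Step 7
Reactants: 16 methyl 4-allyloxy-6-[2-(4-allyloxyphenyl)ethyl]-2-hydroxy-3-(3-methylbut-2-enyl)benzoate
Product: 17 methyl 2,4-dihydroxy-6-[2-(4-hydroxyphenyl)ethyl]-3-(3-methylbut-2-enyl)benzoate
Conditions: Pd(PPh3)4 (5 mol %), morpholine (6 equiv), THF, rt
Reagents that add atoms: none
Why: Tsuji–Trost-type allyl transfer, in which zerovalent palladium ionizes both aryl allyl ethers to π-allyl complexes that morpholine captures, while the C-bound prenyl group and the methyl ester offer no leaving group and stay intact.

Step 8
Reactants: 17 methyl 2,4-dihydroxy-6-[2-(4-hydroxyphenyl)ethyl]-3-(3-methylbut-2-enyl)benzoate; 18 3-methylbut-2-enal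
Product: 19 methyl 7-hydroxy-5-[2-(4-hydroxyphenyl)ethyl]-2,2-dimethyl-8-(3-methylbut-2-enyl)-2H-chromene-6-carboxylate (target)
Conditions: 18 (2 equiv), ethylenediammonium diacetate (20 mol %), xylene, 140 °C
Reagents that add atoms: none
Why: Amine-salt-catalysed chromene annulation of a resorcinol with an enal (Knoevenagel-type C-alkylation, loss of water to an ortho-quinone methide, oxa-6π electrocyclization), which can only engage the 4-hydroxyl and benzoate C5, because C3 is blocked by prenyl, the chelated 2-hydroxyl has no free ortho carbon and the 4-hydroxyphenyl ring lacks resorcinol-type activation.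

**Compound list**

1 | 4-hydroxybenzyl alcohol | OCc1ccc(O)cc1 | starting material
2 | allyl bromide (3-bromoprop-1-ene) | C=CCBr | starting material
3 | 4-(allyloxy)benzyl alcohol | OCc1ccc(OCC=C)cc1 | intermediate
4 | 4-(allyloxy)benzyl bromide | BrCc1ccc(OCC=C)cc1 | intermediate
5 | 4-hydroxy-6-methylpyran-2-one | CC1=CC(O)=CC(=O)O1 | starting material
6 | 3-methylbut-2-enyl acetate | CC(=O)OCC=C(C)C | starting material
7 | 4-hydroxy-6-methyl-3-(3-methylbut-2-enyl)pyran-2-one | CC1=CC(O)=C(CC=C(C)C)C(=O)O1 | intermediate
8 | 6-[2-(4-allyloxyphenyl)ethyl]-4-hydroxy-3-(3-methylbut-2-enyl)pyran-2-one | OC1=C(CC=C(C)C)C(=O)OC(CCc2ccc(OCC=C)cc2)=C1 | intermediate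
9 | allyl alcohol (prop-2-en-1-ol) | C=CCO | starting material
10 | 4-allyloxy-6-[2-(4-allyloxyphenyl)ethyl]-3-(3-methylbut-2-enyl)pyran-2-one | C=CCOC1=C(CC=C(C)C)C(=O)OC(CCc2ccc(OCC=C)cc2)=C1 | intermediate
11 | 1-(tert-butyldimethylsilyloxy)-1-methoxyethene | COC(=C)O[Si](C)(C)C(C)(C)C | starting material
12 | 4-allyloxy-6-[2-(4-allyloxyphenyl)ethyl]-2-methoxy-3-(3-methylbut-2-enyl)pyrylium trifluoromethanesulfonate (not isolated, step 6) | COc1[o+]c(CCc2ccc(OCC=C)cc2)cc(OCC=C)c1CC=C(C)C.[O-]S(=O)(=O)C(F)(F)F | intermediate
13 | methyl 2-[4-allyloxy-2-[2-(4-allyloxyphenyl)ethyl]-6-methoxy-5-(3-methylbut-2-enyl)-2H-pyran-2-yl]acetate, racemic (not isolated, step 6) | COC(=O)CC1(CCc2ccc(OCC=C)cc2)C=C(OCC=C)C(CC=C(C)C)=C(OC)O1 | intermediate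
14 | dimethyl (2E,4Z)-3-allyloxy-5-[2-(4-allyloxyphenyl)ethyl]-2-(3-methylbut-2-enyl)hepta-2,4-dienedioate (not isolated, step 6) | COC(=O)C/C(CCc1ccc(OCC=C)cc1)=C\C(OCC=C)=C(\CC=C(C)C)C(=O)OC | intermediate
15 | methyl 4-allyloxy-6-[2-(4-allyloxyphenyl)ethyl]-3-(3-methylbut-2-enyl)-2-oxocyclohexa-3,5-diene-1-carboxylate, racemic keto tautomer (not isolated, step 6) | COC(=O)C1C(=O)C(CC=C(C)C)=C(OCC=C)C=C1CCc1ccc(OCC=C)cc1 | intermediate
16 | methyl 4-allyloxy-6-[2-(4-allyloxyphenyl)ethyl]-2-hydroxy-3-(3-methylbut-2-enyl)benzoate | COC(=O)c1c(O)c(CC=C(C)C)c(OCC=C)cc1CCc1ccc(OCC=C)cc1 | intermediate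
17 | methyl 2,4-dihydroxy-6-[2-(4-hydroxyphenyl)ethyl]-3-(3-methylbut-2-enyl)benzoate | COC(=O)c1c(O)c(CC=C(C)C)c(O)cc1CCc1ccc(O)cc1 | intermediate
18 | 3-methylbut-2-enal | CC(C)=CC=O | starting material
19 | methyl 7-hydroxy-5-[2-(4-hydroxyphenyl)ethyl]-2,2-dimethyl-8-(3-methylbut-2-enyl)-2H-chromene-6-carboxylate | COC(=O)c1c(O)c(CC=C(C)C)c2c(c1CCc1ccc(O)cc1)C=CC(C)(C)O2 | target

**Count and risks**

Total steps: 8. Longest linear sequence: 7 steps (1, 2, 4, 5, 6, 7, 8, from 4-hydroxybenzyl alcohol); the pyrone branch (step 3) joins at step 4.

Steps most likely to fail: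

1. Step 6 (proposed new method). The ketene acetal may add at an alkoxy-bearing ring carbon and displace alkoxide instead of entering at C6. The pyrylium ion may also shed its allyl group, or methoxide may exchange the allyloxy group of the β-alkoxy acrylate before ring closure. The fallback uses known chemistry, sets out from 4 and returns at 16. Commercial methyl 2,4-dihydroxy-6-methylbenzoate would be allylated with 2 (K2CO3, acetone) at the non-chelated 4-hydroxyl to give methyl 4-allyloxy-2-hydroxy-6-methylbenzoate F1. The phenoxide/benzylic dianion of F1 (lithium diisopropylamide, 2.2 equiv, THF, −78 °C, lateral lithiation of the ortho-toluate) would be alkylated with 4 to give methyl 4-allyloxy-6-[2-(4-allyloxyphenyl)ethyl]-2-hydroxybenzoate F2. The sodium phenoxide of F2 (NaH, toluene) would then be C-prenylated with 1-bromo-3-methylbut-2-ene at the position ortho to the phenoxide oxygen, between the two oxygens, to give 16.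

2. Step 8. Carbon–carbon bond formation at benzoate C5, which is flanked by the hydroxyl and the arylethyl chain, may be slow, so that self-condensation of the enal or attack on the unprotected hydroxyphenyl ring competes. The fallback sets out from 17 and returns at 19. The most acidic hydroxyl of 17 (position 4, para to the ester) would be alkylated with 3-chloro-3-methylbut-1-yne (K2CO3, 1 equiv, KI, CuI cat., acetone) to give methyl 2-hydroxy-6-[2-(4-hydroxyphenyl)ethyl]-3-(3-methylbut-2-enyl)-4-(2-methylbut-3-yn-2-yloxy)benzoate F3. Heating F3 in N,N-diethylaniline at 140 °C should bring about aryl propargyl Claisen rearrangement to C5, 1,5-hydrogen shift and oxa-6π electrocyclization to 19.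

3. Step 3. The enolate may attack the substituted terminus of the π-allyl complex (1,1-dimethylallyl product), C3 may be allylated twice, or the O-allyl ether may persist. The fallback builds the pyrone ring with the prenyl group in place; it sets out from 2 and returns at 8, so that steps 1 to 4 fall away. Commercial methyl 3-(4-hydroxyphenyl)propanoate would be allylated with 2 (K2CO3, acetone) to give methyl 3-(4-allyloxyphenyl)propanoate F4. Methyl acetoacetate would be alkylated with 1-bromo-3-methylbut-2-ene (K2CO3, acetone) to give methyl 2-(3-methylbut-2-enyl)-3-oxobutanoate F5. The dianion of F5 (NaH, then n-BuLi, THF, 0 °C, two equivalents) would be acylated at its terminal carbon by F4 to give methyl 7-(4-allyloxyphenyl)-2-(3-methylbut-2-enyl)-3,5-dioxoheptanoate F6. DBU in refluxing toluene should then lactonize F6 to 8.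

Further compounds
F1 | step 6 | methyl 4-allyloxy-2-hydroxy-6-methylbenzoate | COC(=O)c1c(O)cc(OCC=C)cc1C
F2 | step 6 | methyl 4-allyloxy-6-[2-(4-allyloxyphenyl)ethyl]-2-hydroxybenzoate | COC(=O)c1c(O)cc(OCC=C)cc1CCc1ccc(OCC=C)cc1
F3 | step 8 | methyl 2-hydroxy-6-[2-(4-hydroxyphenyl)ethyl]-3-(3-methylbut-2-enyl)-4-(2-methylbut-3-yn-2-yloxy)benzoate | COC(=O)c1c(O)c(CC=C(C)C)c(OC(C)(C)C#C)cc1CCc1ccc(O)cc1
F4 | step 3 | methyl 3-(4-allyloxyphenyl)propanoate | COC(=O)CCc1ccc(OCC=C)cc1
F5 | step 3 | methyl 2-(3-methylbut-2-enyl)-3-oxobutanoate | COC(=O)C(CC=C(C)C)C(C)=O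
F6 | step 3 | methyl 7-(4-allyloxyphenyl)-2-(3-methylbut-2-enyl)-3,5-dioxoheptanoate | COC(=O)C(CC=C(C)C)C(=O)CC(=O)CCc1ccc(OCC=C)cc1
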